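**Retrosynthetic overview**
1. Last bond: regioselective Yamaguchi esterification of the allylic 9-OH of an 8,9-diol with (2S,3R)-2,3-dimethyloxirane-2-carboxylic acid (Sharpless epoxidation of tiglyl alcohol, then oxidation); the diol is unmasked from an acetonide just before.
2. Ten-membered ring: ring-closing metathesis at C1=C10 (allyl group on C3, isopropenyl group on C9), with Z geometry expected from ring strain.
3. α-Methylene-γ-lactone with C6 and C7: syn-selective indium Barbier allylation and lactonisation, joining a tartrate-derived 2-(bromomethyl)acrylate (C7–C14) to a butenolide-derived lactol (C1–C6, C15).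
4. Fragments: the bromide from dimethyl 2,3-O-isopropylidene-L-tartrate (C8, C9) by Weinreb mono-addition, Wittig and Morita–Baylis–Hillman chemistry; the lactol from Keck allylation (C3) and directed carbomagnesiation/carboxylation (Z-C4=C5).
5. Ring order: dioxolane (from the chiral pool, temporary), then butenolide (temporary, holds the Z-alkene), then γ-lactone, then the ten-membered carbocycle; the oxirane is brought in preformed.

Assumption: the SMILES is taken literally (1(10)Z,4Z-diene; cis-fused 12,6-lactone, 6S,7R; 3S,8S,9S; (2S,3R)-epoxy ester with cis methyl groups), and germacrane numbering C1–C15 is used for positions.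

Step 1
Reactants: 1 dimethyl (4R,5R)-2,2-dimethyl-1,3-dioxolane-4,5-dicarboxylate (dimethyl 2,3-O-isopropylidene-L-tartrate)
Product: 2 (4R,5R)-N4,N5-dimethoxy-N4,N5,2,2-tetramethyl-1,3-dioxolane-4,5-dicarboxamide
Conditions: MeNH(OMe)·HCl, i-PrMgCl, THF, −20 → 0 °C
Reagents that add atoms: N,O-dimethylhydroxylamine hydrochloride, CNOC.Cl
Why: Weinreb amidation of both esters through the magnesium amide, the two stereocentres (future C8 and C9) coming unchanged from L-tartaric acid.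

Step 2
Reactants: 2 (4R,5R)-N4,N5-dimethoxy-N4,N5,2,2-tetramethyl-1,3-dioxolane-4,5-dicarboxamide
Product: 3 (4R,5R)-5-acetyl-N-methoxy-N,2,2-trimethyl-1,3-dioxolane-4-carboxamide
Conditions: MeMgBr (1.05 equiv), THF, −78 → −20 °C
Reagents that add atoms: methylmagnesium bromide, C[Mg]Br
Why: Weinreb ketone synthesis used as a desymmetrising mono-addition, because the magnesium-chelated tetrahedral adduct is stable and anionic and so holds back both over-addition and attack at the second amide, with no stereocentre affected.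

Step 3
Reactants: 3 (4R,5R)-5-acetyl-N-methoxy-N,2,2-trimethyl-1,3-dioxolane-4-carboxamide
Product: 4 (4R,5S)-N-methoxy-N,2,2-trimethyl-5-(prop-1-en-2-yl)-1,3-dioxolane-4-carboxamide
Conditions: Ph3PCH3Br, KN(SiMe3)2, THF, 0 °C; then 3, −78 → 0 °C
Reagents that add atoms: methyltriphenylphosphonium bromide, C[P+](c1ccccc1)(c1ccccc1)c1ccccc1.[Br-]
Why: Wittig methylenation of the ketone, much faster than attack on the Weinreb amide, gives the isopropenyl group (C10, C14) and changes the C5 descriptor from R to S only through CIP priorities.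

Step 4
Reactants: 4 (4R,5S)-N-methoxy-N,2,2-trimethyl-5-(prop-1-en-2-yl)-1,3-dioxolane-4-carboxamide
Product: 5 (4R,5S)-2,2-dimethyl-5-(prop-1-en-2-yl)-1,3-dioxolane-4-carbaldehyde
Conditions: i-Bu2AlH, THF, −78 °C
Reagents that add atoms: none
Why: Weinreb amide reduction stops at the aldehyde through the chelated aluminium hemiaminal, and the α-stereocentre is kept because the trans-dioxolane is also the thermodynamic isomer (used crude).

Step 5
Reactants: 5 (4R,5S)-2,2-dimethyl-5-(prop-1-en-2-yl)-1,3-dioxolane-4-carbaldehyde; 6 methyl acrylate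
Product: 7 methyl 2-{hydroxy[(4S,5S)-2,2-dimethyl-5-(prop-1-en-2-yl)-1,3-dioxolan-4-yl]methyl}prop-2-enoate (mixture of carbinol epimers)
Conditions: DABCO (0.5 equiv), 6 (3 equiv), dioxane/H2O (1:1), rt
Reagents that add atoms: none
Why: Morita–Baylis–Hillman reaction, whose new carbinol centre forms unselectively but is erased in step 6.

Step 6
Reactants: 7 methyl 2-{hydroxy[(4S,5S)-2,2-dimethyl-5-(prop-1-en-2-yl)-1,3-dioxolan-4-yl]methyl}prop-2-enoate
Product: 8 methyl (2Z)-2-(bromomethyl)-3-[(4S,5S)-2,2-dimethyl-5-(prop-1-en-2-yl)-1,3-dioxolan-4-yl]prop-2-enoate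
Conditions: NBS, Me2S (premixed), CH2Cl2, 0 °C → rt
Reagents that add atoms: N-bromosuccinimide, O=C1CCC(=O)N1Br
Why: Corey–Kim-type activation of the allylic alcohol and SN2′ displacement by bromide give the thermodynamically preferred (2Z)-2-(bromomethyl)enoate (β-H cis to the ester), with no free NBS left to attack the isopropenyl group.

Step 7
Reactants: 9 3-(trimethylsilyl)prop-2-ynal
Product: 11 (3S)-hex-5-en-1-yn-3-ol, via silyl alkynol 10 (not isolated)
Conditions: allylSnBu3, (S)-BINOL (10 mol%), Ti(OiPr)4 (10 mol%), 4 Å MS, CH2Cl2, −20 °C; then K2CO3, MeOH, rt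
Reagents that add atoms: allyltributylstannane, C=CC[Sn](CCCC)(CCCC)CCCC
Why: Keck asymmetric allylation, in which the (S)-BINOL–titanium Lewis acid directs allyl transfer to the Si face of the ynal and so sets the future C3 as S, followed by methanolytic C-desilylation.

Step 8
Reactants: 11 (3S)-hex-5-en-1-yn-3-ol
Product: 14 (5S)-4-methyl-5-(prop-2-en-1-yl)furan-2(5H)-one, via oxamagnesacycle 12 (not isolated), via hydroxy acid 13 (not isolated)
Conditions: MeMgBr (3.5 equiv), CuI (10 mol%), Et2O, −10 °C → rt; then CO2, −20 °C → rt; then 2 M HCl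
Reagents that add atoms: methylmagnesium bromide, C[Mg]Br; carbon dioxide, O=C=O
Why: Alkoxide-directed, copper-catalysed anti-carbomagnesiation (Duboudin carbomagnesiation) puts the methyl group on the carbinol-side alkyne carbon and magnesium on the terminus cis to the alkoxide, so carboxylation and acid lactonisation lock C4=C5 as Z inside the butenolide while the carbinol centre is untouched.

Step 9
Reactants: 14 (5S)-4-methyl-5-(prop-2-en-1-yl)furan-2(5H)-one
Product: 15 (5S)-4-methyl-5-(prop-2-en-1-yl)-2,5-dihydrofuran-2-ol (anomer mixture)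
Conditions: i-Bu2AlH (1.1 equiv), CH2Cl2, −78 °C
Reagents that add atoms: none
Why: Partial 1,2-reduction of the lactone carbonyl gives the lactol, a masked (Z)-γ-hydroxy enal whose ring preserves the alkene geometry (neutral work-up to avoid dehydration to the furan).

Step 10
Reactants: 8 methyl (2Z)-2-(bromomethyl)-3-[(4S,5S)-2,2-dimethyl-5-(prop-1-en-2-yl)-1,3-dioxolan-4-yl]prop-2-enoate; 15 (5S)-4-methyl-5-(prop-2-en-1-yl)-2,5-dihydrofuran-2-ol
Product: 18 (4S,5S)-4-[(4S,5S)-2,2-dimethyl-5-(prop-1-en-2-yl)-1,3-dioxolan-4-yl]-5-[(1Z,3S)-3-hydroxy-2-methylhexa-1,5-dien-1-yl]-3-methylideneoxolan-2-one, via open-chain hydroxy enal 16 (not isolated), via hydroxy ester 17 (not isolated)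
Conditions: indium powder, THF/H2O (1:1), rt; then PPTS (cat.), toluene, 50 °C
Reagents that add atoms: none
Why: Indium-mediated Barbier allylation (SE2′) through a Zimmerman–Traxler chair with the γ-substituent cis to the CH2–In arm axial gives the syn adduct (hence the cis-fused lactone after acid-catalysed lactonisation), while the aldehyde adds to the face of C7 anti to C9 of the dioxolane in the A(1,3)-minimised rotamer (H8 in plane, O8 on the indium side), which sets C6 and C7 relative to the tartrate-derived C8.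

Step 11
Reactants: 18 (4S,5S)-4-[(4S,5S)-2,2-dimethyl-5-(prop-1-en-2-yl)-1,3-dioxolan-4-yl]-5-[(1Z,3S)-3-hydroxy-2-methylhexa-1,5-dien-1-yl]-3-methylideneoxolan-2-one
Product: 19 (1Z,3S)-1-{(2S,3S)-3-[(4S,5S)-2,2-dimethyl-5-(prop-1-en-2-yl)-1,3-dioxolan-4-yl]-4-methylidene-5-oxooxolan-2-yl}-2-methylhexa-1,5-dien-3-yl acetate
Conditions: Ac2O, pyridine, DMAP (cat.), CH2Cl2, 0 °C → rt
Reagents that add atoms: acetic anhydride, CC(=O)OC(C)=O
Why: Acylation of the only free hydroxyl (C3) with retention of configuration.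

Step 12
Reactants: 19 (1Z,3S)-1-{(2S,3S)-3-[(4S,5S)-2,2-dimethyl-5-(prop-1-en-2-yl)-1,3-dioxolan-4-yl]-4-methylidene-5-oxooxolan-2-yl}-2-methylhexa-1,5-dien-3-yl acetate
Product: 20 (1(10)Z,3S,4Z,6S,7S,8S,9S)-3-acetoxy-8,9-(isopropylidenedioxy)germacra-1(10),4,11(13)-trien-12,6-olide
Conditions: second-generation Grubbs catalyst (10 mol%), toluene (1 mM), 80 °C
Reagents that add atoms: none
Why: Ring-closing metathesis in which the ruthenium carbene forms at the unhindered C1 vinyl group and closes onto the isopropenyl group with loss of ethene, the cis-fused ten-membered ring that already holds a Z-alkene taking up the new trisubstituted alkene in the less strained Z geometry, with no stereocentre touched and the conjugated exo-methylene a poor metathesis partner.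

Step 13
Reactants: 20 (1(10)Z,3S,4Z,6S,7S,8S,9S)-3-acetoxy-8,9-(isopropylidenedioxy)germacra-1(10),4,11(13)-trien-12,6-olide
Product: 21 (1(10)Z,3S,4Z,6S,7R,8S,9S)-3-acetoxy-8,9-dihydroxygermacra-1(10),4,11(13)-trien-12,6-olide
Conditions: AcOH/H2O (4:1), 45 °C
Reagents that add atoms: none
Why: Mild acid hydrolysis of the isopropylidene acetal leaves the allylic acetate, the α-methylene lactone and the Z,Z-diene intact, and the C7 descriptor changes from S to R only through CIP priorities.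

Step 14
Reactants: 22 (2E)-2-methylbut-2-en-1-ol (tiglyl alcohol)
Product: 23 [(2R,3R)-2,3-dimethyloxiran-2-yl]methanol
Conditions: t-BuOOH, Ti(OiPr)4 (10 mol%), D-(−)-diethyl tartrate (12 mol%), 4 Å MS, CH2Cl2, −20 °C
Reagents that add atoms: tert-butyl hydroperoxide, CC(C)(C)OO
Why: Sharpless asymmetric epoxidation, in which D-(−)-tartrate delivers oxygen to the face that gives the (2R,3R)-epoxy alcohol and the E-alkene geometry becomes the cis relationship of the two methyl groups.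

Step 15
Reactants: 23 [(2R,3R)-2,3-dimethyloxiran-2-yl]methanol
Product: 24 (2S,3R)-2,3-dimethyloxirane-2-carboxylic acid
Conditions: RuCl3 (2 mol%), NaIO4, MeCN/EtOAc/H2O, 0 °C → rt
Reagents that add atoms: water, O
Why: RuO4-mediated oxidation (Sharpless conditions) takes the primary alcohol to the acid without opening the epoxide, the C2 descriptor changing from R to S only through CIP priorities.

Step 16
Reactants: 21 (1(10)Z,3S,4Z,6S,7R,8S,9S)-3-acetoxy-8,9-dihydroxygermacra-1(10),4,11(13)-trien-12,6-olide; 24 (2S,3R)-2,3-dimethyloxirane-2-carboxylic acid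
Product: 26 (1(10)Z,3S,4Z,6S,7R,8S,9S)-3-acetoxy-8-hydroxy-9-[(2S,3R)-2,3-dimethyloxirane-2-carbonyloxy]germacra-1(10),4,11(13)-trien-12,6-olide (CNP0137407.7), via mixed anhydride 25 (not isolated)
Conditions: 24 (1.2 equiv), 2,4,6-Cl3C6H2COCl, Et3N, THF, 0 °C; then 21, DMAP, toluene, 0 °C → rt
Reagents that add atoms: none
Why: Yamaguchi esterification, in which the bulky DMAP-activated mixed anhydride acylates the allylic 9-OH (flanked by an sp2 carbon) in preference to the 8-OH next to the ring-fusion methine, with retention at every stereocentre and without opening the epoxide.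

**Compound list**
1 | dimethyl (4R,5R)-2,2-dimethyl-1,3-dioxolane-4,5-dicarboxylate | COC(=O)[C@@H]1OC(C)(C)O[C@H]1C(=O)OC | starting material
2 | (4R,5R)-N4,N5-dimethoxy-N4,N5,2,2-tetramethyl-1,3-dioxolane-4,5-dicarboxamide | CON(C)C(=O)[C@@H]1OC(C)(C)O[C@H]1C(=O)N(C)OC | intermediate
3 | (4R,5R)-5-acetyl-N-methoxy-N,2,2-trimethyl-1,3-dioxolane-4-carboxamide | CON(C)C(=O)[C@@H]1OC(C)(C)O[C@H]1C(C)=O | intermediate
4 | (4R,5S)-N-methoxy-N,2,2-trimethyl-5-(prop-1-en-2-yl)-1,3-dioxolane-4-carboxamide | CON(C)C(=O)[C@@H]1OC(C)(C)O[C@H]1C(C)=C | intermediate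
5 | (4R,5S)-2,2-dimethyl-5-(prop-1-en-2-yl)-1,3-dioxolane-4-carbaldehyde | O=C[C@@H]1OC(C)(C)O[C@H]1C(C)=C | intermediate
6 | methyl acrylate | C=CC(=O)OC | starting material
7 | methyl 2-{hydroxy[(4S,5S)-2,2-dimethyl-5-(prop-1-en-2-yl)-1,3-dioxolan-4-yl]methyl}prop-2-enoate (carbinol epimers) | C=C(C(=O)OC)C(O)[C@@H]1OC(C)(C)O[C@H]1C(C)=C | intermediate
8 | methyl (2Z)-2-(bromomethyl)-3-[(4S,5S)-2,2-dimethyl-5-(prop-1-en-2-yl)-1,3-dioxolan-4-yl]prop-2-enoate | COC(=O)/C(CBr)=C/[C@@H]1OC(C)(C)O[C@H]1C(C)=C | intermediate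
9 | 3-(trimethylsilyl)prop-2-ynal | C[Si](C)(C)C#CC=O | starting material
10 | (3S)-1-(trimethylsilyl)hex-5-en-1-yn-3-ol | C=CC[C@H](O)C#C[Si](C)(C)C | intermediate
11 | (3S)-hex-5-en-1-yn-3-ol | C=CC[C@H](O)C#C | intermediate
12 | (5S)-4-methyl-5-(prop-2-en-1-yl)-2,5-dihydro-1,2-oxamagnesole (chelated alkenylmagnesium alkoxide) | C=CC[C@@H]1O[Mg]C=C1C | intermediate
13 | (2Z,4S)-4-hydroxy-3-methylhepta-2,6-dienoic acid | C=CC[C@H](O)/C(C)=C\C(=O)O | intermediate
14 | (5S)-4-methyl-5-(prop-2-en-1-yl)furan-2(5H)-one | C=CC[C@@H]1OC(=O)C=C1C | intermediate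
15 | (5S)-4-methyl-5-(prop-2-en-1-yl)-2,5-dihydrofuran-2-ol (anomer mixture) | C=CC[C@@H]1OC(O)C=C1C | intermediate
16 | (2Z,4S)-4-hydroxy-3-methylhepta-2,6-dienal | C=CC[C@H](O)/C(C)=C\C=O | intermediate
17 | methyl (3S,4S,5Z,7S)-3-[(4S,5S)-2,2-dimethyl-5-(prop-1-en-2-yl)-1,3-dioxolan-4-yl]-4,7-dihydroxy-6-methyl-2-methylidenedeca-5,9-dienoate | COC(=O)C(=C)[C@@H]([C@@H](O)/C=C(/C)[C@@H](O)CC=C)[C@@H]1OC(C)(C)O[C@H]1C(C)=C | intermediate
18 | (4S,5S)-4-[(4S,5S)-2,2-dimethyl-5-(prop-1-en-2-yl)-1,3-dioxolan-4-yl]-5-[(1Z,3S)-3-hydroxy-2-methylhexa-1,5-dien-1-yl]-3-methylideneoxolan-2-one | C=C1C(=O)O[C@@H](/C=C(/C)[C@@H](O)CC=C)[C@H]1[C@@H]2OC(C)(C)O[C@H]2C(C)=C | intermediate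
19 | (1Z,3S)-1-{(2S,3S)-3-[(4S,5S)-2,2-dimethyl-5-(prop-1-en-2-yl)-1,3-dioxolan-4-yl]-4-methylidene-5-oxooxolan-2-yl}-2-methylhexa-1,5-dien-3-yl acetate | C=C1C(=O)O[C@@H](/C=C(/C)[C@@H](OC(C)=O)CC=C)[C@H]1[C@@H]2OC(C)(C)O[C@H]2C(C)=C | intermediate
20 | (1(10)Z,3S,4Z,6S,7S,8S,9S)-3-acetoxy-8,9-(isopropylidenedioxy)germacra-1(10),4,11(13)-trien-12,6-olide | C=C1C(=O)O[C@H]2/C=C(/C)[C@@H](OC(C)=O)C/C=C(/C)[C@@H]3OC(C)(C)O[C@H]3[C@@H]12 | intermediate
21 | (1(10)Z,3S,4Z,6S,7R,8S,9S)-3-acetoxy-8,9-dihydroxygermacra-1(10),4,11(13)-trien-12,6-olide | C=C1C(=O)O[C@H]2/C=C(/C)[C@@H](OC(C)=O)C/C=C(/C)[C@H](O)[C@@H](O)[C@@H]12 | intermediate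
22 | (2E)-2-methylbut-2-en-1-ol | C/C=C(\C)CO | starting material
23 | [(2R,3R)-2,3-dimethyloxiran-2-yl]methanol | OC[C@@]1(C)O[C@@H]1C | intermediate
24 | (2S,3R)-2,3-dimethyloxirane-2-carboxylic acid | OC(=O)[C@@]1(C)O[C@@H]1C | intermediate
25 | (2S,3R)-2,3-dimethyloxirane-2-carboxylic 2,4,6-trichlorobenzoic anhydride | O=C(OC(=O)[C@@]1(C)O[C@@H]1C)c1c(Cl)cc(Cl)cc1Cl | intermediate
26 | (1(10)Z,3S,4Z,6S,7R,8S,9S)-3-acetoxy-8-hydroxy-9-[(2S,3R)-2,3-dimethyloxirane-2-carbonyloxy]germacra-1(10),4,11(13)-trien-12,6-olide | C=C1C(=O)O[C@H]2/C=C(/C)[C@@H](OC(C)=O)C/C=C(/C)[C@H](OC(=O)[C@@]3(C)O[C@@H]3C)[C@@H](O)[C@@H]12 | target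

**Totals**
Total step count: 16. Longest linear sequence: 11 steps (steps 1–6, 10–13 and 16, from 1).

**Three steps most likely to fail, each with a fallback**

Step 10 (Barbier union). The syn (cis-lactone) outcome is reliable, but the face of C7 chosen relative to the dioxolane rests on a steric/chelation model, and the lactol partner can dehydrate to a furan. The fallback sets out from 8 and comes back at 18. Borylation of 8 with B2pin2 and catalytic Pd2(dba)3 (toluene, 50 °C) gives methyl (2E)-3-[(4S,5S)-2,2-dimethyl-5-(prop-1-en-2-yl)-1,3-dioxolan-4-yl]-2-[(4,4,5,5-tetramethyl-1,3,2-dioxaborolan-2-yl)methyl]prop-2-enoate F1. F1 and lactol 15 (reacting as 16) are then combined with the chiral phosphoric acid (R)-TRIP (5 mol%, toluene, 4 Å MS, −30 °C → rt). The catalyst, not the dioxolane, now selects the aldehyde face in a closed boron chair (Re face expected, giving 6S), and the cis γ-substituent fixes C7, which gives the borate ester F2. Aqueous work-up gives 17, and PPTS closes the lactone to 18.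

Step 12 (ring-closing metathesis). Closure onto the hindered isopropenyl group next to the dioxolane may be too slow, leading to oligomers. The fallback is a relay metathesis that delivers the catalyst to C10 from a sacrificial tether; it sets out from 3 and comes back at 20. Wittig reaction of 3 with the ylide from (hex-5-en-1-yl)triphenylphosphonium bromide (KN(SiMe3)2, THF, −78 → 0 °C) gives the relay amide F3 (alkene geometry irrelevant). The conditions of steps 4, 5, 6, 10 and 11 (i-Bu2AlH; 6 with DABCO; NBS/Me2S; 15 with indium powder then PPTS; Ac2O) then give in turn aldehyde F4, Morita–Baylis–Hillman adduct F5, bromide F6, hydroxy ester F7 (not isolated), lactone alcohol F8 and acetate F9. With the second-generation Grubbs catalyst (toluene, 1 mM, 80 °C) the terminal alkene of the tether is loaded first and cyclopentene is expelled. The ruthenium carbene is thereby placed on C10 and closes onto the unhindered C1 vinyl group to give 20.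

Step 16 (O9-selective acylation). If O8 proves the more reactive hydroxyl, direct esterification gives the wrong regioisomer or mixtures. The fallback is a protecting-group detour that uses the same bias in reverse; it sets out from 21 and comes back at 26. Silylation with TESCl and imidazole (DMF, −40 °C) caps the more reactive O8 to give the 8-O-triethylsilyl ether F10. Yamaguchi esterification with 25 (DMAP, toluene) at the remaining 9-OH gives the silyl-protected ester F11, and HF·pyridine (THF, 0 °C), which does not promote acyl migration, releases 26.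

**Further compounds**
F1 | step 10 | methyl (2E)-3-[(4S,5S)-2,2-dimethyl-5-(prop-1-en-2-yl)-1,3-dioxolan-4-yl]-2-[(4,4,5,5-tetramethyl-1,3,2-dioxaborolan-2-yl)methyl]prop-2-enoate | COC(=O)/C(CB1OC(C)(C)C(C)(C)O1)=C/[C@@H]2OC(C)(C)O[C@H]2C(C)=C
F2 | step 10 | methyl (3S,4S,5Z,7S)-3-[(4S,5S)-2,2-dimethyl-5-(prop-1-en-2-yl)-1,3-dioxolan-4-yl]-7-hydroxy-6-methyl-2-methylidene-4-[(4,4,5,5-tetramethyl-1,3,2-dioxaborolan-2-yl)oxy]deca-5,9-dienoate | COC(=O)C(=C)[C@@H]([C@@H](OB1OC(C)(C)C(C)(C)O1)/C=C(/C)[C@@H](O)CC=C)[C@@H]2OC(C)(C)O[C@H]2C(C)=C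
F3 | step 12 | (4R,5S)-N-methoxy-N,2,2-trimethyl-5-(octa-2,7-dien-2-yl)-1,3-dioxolane-4-carboxamide | CON(C)C(=O)[C@@H]1OC(C)(C)O[C@H]1C(C)=CCCCC=C
F4 | step 12 | (4R,5S)-2,2-dimethyl-5-(octa-2,7-dien-2-yl)-1,3-dioxolane-4-carbaldehyde | O=C[C@@H]1OC(C)(C)O[C@H]1C(C)=CCCCC=C
F5 | step 12 | methyl 2-{hydroxy[(4S,5S)-2,2-dimethyl-5-(octa-2,7-dien-2-yl)-1,3-dioxolan-4-yl]methyl}prop-2-enoate | C=C(C(=O)OC)C(O)[C@@H]1OC(C)(C)O[C@H]1C(C)=CCCCC=C
F6 | step 12 | methyl (2Z)-2-(bromomethyl)-3-[(4S,5S)-2,2-dimethyl-5-(octa-2,7-dien-2-yl)-1,3-dioxolan-4-yl]prop-2-enoate | COC(=O)/C(CBr)=C/[C@@H]1OC(C)(C)O[C@H]1C(C)=CCCCC=C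
F7 | step 12 | methyl (3S,4S,5Z,7S)-3-[(4S,5S)-2,2-dimethyl-5-(octa-2,7-dien-2-yl)-1,3-dioxolan-4-yl]-4,7-dihydroxy-6-methyl-2-methylidenedeca-5,9-dienoate | COC(=O)C(=C)[C@@H]([C@@H](O)/C=C(/C)[C@@H](O)CC=C)[C@@H]1OC(C)(C)O[C@H]1C(C)=CCCCC=C
F8 | step 12 | (4S,5S)-4-[(4S,5S)-2,2-dimethyl-5-(octa-2,7-dien-2-yl)-1,3-dioxolan-4-yl]-5-[(1Z,3S)-3-hydroxy-2-methylhexa-1,5-dien-1-yl]-3-methylideneoxolan-2-one | C=C1C(=O)O[C@@H](/C=C(/C)[C@@H](O)CC=C)[C@H]1[C@@H]2OC(C)(C)O[C@H]2C(C)=CCCCC=C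
F9 | step 12 | (1Z,3S)-1-{(2S,3S)-3-[(4S,5S)-2,2-dimethyl-5-(octa-2,7-dien-2-yl)-1,3-dioxolan-4-yl]-4-methylidene-5-oxooxolan-2-yl}-2-methylhexa-1,5-dien-3-yl acetate | C=C1C(=O)O[C@@H](/C=C(/C)[C@@H](OC(C)=O)CC=C)[C@H]1[C@@H]2OC(C)(C)O[C@H]2C(C)=CCCCC=C
F10 | step 16 | (1(10)Z,3S,4Z,6S,7S,8S,9S)-3-acetoxy-9-hydroxy-8-(triethylsilyloxy)germacra-1(10),4,11(13)-trien-12,6-olide | C=C1C(=O)O[C@H]2/C=C(/C)[C@@H](OC(C)=O)C/C=C(/C)[C@H](O)[C@@H](O[Si](CC)(CC)CC)[C@@H]12
F11 | step 16 | (1(10)Z,3S,4Z,6S,7S,8S,9S)-3-acetoxy-9-[(2S,3R)-2,3-dimethyloxirane-2-carbonyloxy]-8-(triethylsilyloxy)germacra-1(10),4,11(13)-trien-12,6-olide | C=C1C(=O)O[C@H]2/C=C(/C)[C@@H](OC(C)=O)C/C=C(/C)[C@H](OC(=O)[C@@]3(C)O[C@@H]3C)[C@@H](O[Si](CC)(CC)CC)[C@@H]12
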